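Ring B is disconnected by a Diels–Alder reaction: diene C7=C6–C5=C10 plus the C8=C9 bond of an allene, buta-2,3-dienoic acid. The feature exploited is that ring B carries an oxygen on C6 peri to the C4 carboxyl, and an exocyclic C8=C17 methylene beside the C9 stereocentre. Tying the C6 oxygen to the carboxyl as a five-membered enol lactone locks the diene s-cis on ring A and leaves the C4 methyl to shield one face; the allene delivers the methylene directly. One cycloaddition thus forms C7–C8 and C9–C10, closes ring B and sets the C10 quaternary centre and C9. The precursor is a bicyclic dienyl enol lactone made by cycloisomerisation of an enantioenriched enyne acid.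

Key step: step 6

Remarks on the chemistry
- Numbering used in all names: decalin carbons C1–C10 (ring A = C1–C5, C10; ring B = C5–C10). C4 bears a methyl and the carboxyl, C10 a methyl, C6 the oxygen, C8 the exocyclic methylene C17, and C9 the side chain C11–C15 with its methyl on C13. The target is (4S,5S,6R,9R,10S): 4-Me, 10-Me and the C9 side chain are cis; 5-H, 6-OAc and 4-CO2H lie on the opposite face.
- Of the two pseudo-enantiomeric 6'-hydroxy cinchona catalysts, the one that gives the (S) adduct in step 1 is identified by a test reaction.
- Assumption: buta-2,3-dienoic acid is taken as commercial (it is otherwise one hydrolysis from its commercial ethyl ester).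

Step 1
Reactants: 1 methyl 2-methyl-3-oxopentanoate (racemic); 2 acrolein
Product: 4 methyl (S)-1,3-dimethyl-2-oxocyclohex-3-ene-1-carboxylate, via Michael adduct 3 (not isolated)
Conditions: 9-O-(phenanthren-9-yl)cupreidine or 9-O-(phenanthren-9-yl)cupreine (10 mol%, the pseudo-enantiomer selected for (S)-3), CH2Cl2, −24 °C; then toluene, p-TsOH·H2O (20 mol%), reflux, Dean–Stark
Reagents that add atoms: none
Why: A bifunctional cinchona-catalysed enantioselective Michael addition of the α-methyl β-keto ester to acrolein should set the C4 quaternary centre by catalyst-controlled face selection at the enol carbon, and the δ-keto aldehyde then closes by acid-catalysed intramolecular aldol condensation (Robinson annulation) in the only ring size open to it.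

Step 2
Reactants: 4 methyl (S)-1,3-dimethyl-2-oxocyclohex-3-ene-1-carboxylate
Product: 6 methyl (S)-1,3-dimethyl-2-(trifluoromethylsulfonyloxy)cyclohex-2-ene-1-carboxylate, via lithium enolate 5 (not isolated)
Conditions: LiBH(s-Bu)3 (L-Selectride), THF, −78 °C; then PhNTf2, −78 °C to rt
Reagents that add atoms: N-phenylbis(trifluoromethanesulfonimide), O=S(=O)(N(c1ccccc1)S(=O)(=O)C(F)(F)F)C(F)(F)F
Why: Conjugate hydride addition to the β-unsubstituted enone (1,2-attack is blocked by the adjacent quaternary carbon) gives a regiodefined enolate that is O-sulfonylated (reductive enol triflate formation); no stereocentre is made or touched.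

Step 3
Reactants: 6 methyl (S)-1,3-dimethyl-2-(trifluoromethylsulfonyloxy)cyclohex-2-ene-1-carboxylate; 7 ethynyltrimethylsilane
Product: 8 methyl (S)-1,3-dimethyl-2-[(trimethylsilyl)ethynyl]cyclohex-2-ene-1-carboxylate
Conditions: PdCl2(PPh3)2 (3 mol%), CuI (6 mol%), Et3N, DMF, rt to 45 °C
Reagents that add atoms: none
Why: Sonogashira coupling of an alkenyl triflate, whose oxidative addition is fast even at a tetrasubstituted alkene.

Step 4
Reactants: 8 methyl (S)-1,3-dimethyl-2-[(trimethylsilyl)ethynyl]cyclohex-2-ene-1-carboxylate
Product: 9 (S)-2-ethynyl-1,3-dimethylcyclohex-2-ene-1-carboxylic acid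
Conditions: LiOH·H2O, THF/MeOH/H2O, 60 °C; then 1 M HCl
Reagents that add atoms: lithium hydroxide, [Li+].[OH-]
Why: Saponification of the hindered methyl ester with concurrent protodesilylation of the alkynylsilane; the quaternary centre cannot epimerise and the alkyne has no propargylic hydrogen to isomerise.

Step 5
Reactants: 9 (S)-2-ethynyl-1,3-dimethylcyclohex-2-ene-1-carboxylic acid
Product: 10 (S)-dienyl enol lactone (4,7a-dimethyl-3-methylidene-tetrahydro-2-benzofuran-1-one that has its ring alkene at C3a=C4)
Conditions: AuCl (5 mol%), K2CO3 (10 mol%), MeCN, rt; filtration through neutral alumina, used at once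
Reagents that add atoms: none
Why: Gold-catalysed 5-exo-dig cycloisomerisation of a γ-alkynoic acid (anti-oxyauration at the internal carbon of the terminal alkyne, then protodeauration) should give the γ-methylidene lactone, which here is the s-cis-locked diene C7=C6–C5=C10.

Step 6
Reactants: 10 (S)-dienyl enol lactone (4,7a-dimethyl-3-methylidene-tetrahydro-2-benzofuran-1-one that has its ring alkene at C3a=C4); 11 buta-2,3-dienoic acid
Product: 12 tricyclic enol-lactone acid (ring B closed; 4-Me, 10-Me and 9-CO2H cis; C5=C6 enol lactone; 8-methylidene)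
Conditions: toluene (1 M), BHT (cat.), dienophile in threefold excess, 90 °C, sealed tube
Reagents that add atoms: none
Why: A concerted but asynchronous [4+2] cycloaddition between the s-cis-locked 2-acyloxy diene C7=C6–C5=C10 of 10 and the electron-poor α,β double bond (C8=C9) of the allenic acid; the closest known reaction type is the Diels–Alder reaction of exocyclic or 2-acyloxy dienes with buta-2,3-dienoates, which react at the conjugated bond and keep the exocyclic methylene. Ring B is closed by an intermolecular suprafacial [4π+2π] addition in which C7–C8 forms ahead of C9–C10. Regiochemistry should follow from the largest HOMO coefficient at C7 (acyloxy on C6, two alkyl groups on C10) meeting the largest LUMO coefficient at the central allene carbon C8, so the carboxyl-bearing C9 bonds to C10. The new quaternary centre C10 is controlled by the existing C4 centre: the lactone holds the C4 methyl nearly perpendicular to the diene plane (an angular methyl), so the dienophile is expected to add to the opposite face and the 10-methyl ends cis to the 4-methyl. C9 is controlled by an exo orientation of the carboxyl, expected because the endo quadrant on the attacked face lies over ring A and its pseudo-axial hydrogens at C3 and C1; exo addition places the C9 carbon substituent cis to the 10-methyl. The step therefore needs face, exo and regio selectivity, secured in turn by the C4 methyl, the ring A methylenes and the donor pattern of the diene, while excess dienophile, a radical inhibitor and a temperature below that of a 1,5-hydrogen shift limit side reactions.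

Step 7
Reactants: 12 tricyclic enol-lactone acid
Product: 14 enol-lactone alcohol (9-CH2OH), via mixed carbonic anhydride 13 (not isolated)
Conditions: i-BuOCOCl, N-methylmorpholine, THF, −15 °C; then NaBH4, H2O, −15 °C, 15 min
Reagents that add atoms: none
Why: Borohydride reduction of a carboxylic acid through its mixed carbonic anhydride, which at −15 °C should be much faster than attack on the enol-lactone carbonyl shielded by the C4 quaternary carbon.

Step 8
Reactants: 14 enol-lactone alcohol
Product: 15 enol-lactone iodide (9-CH2I)
Conditions: I2, PPh3, imidazole, CH2Cl2, 0 °C to rt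
Reagents that add atoms: iodine, II
Why: Appel iodination of the primary alcohol (iodide displaces the alkoxyphosphonium) under neutral conditions that leave the enol lactone and the exocyclic alkene alone.

Step 9
Reactants: 16 prop-2-yn-1-ol
Product: 18 (E)-3-iodo-2-methylprop-2-en-1-ol, via alkenylalane 17 (not isolated)
Conditions: Me3Al (3 equiv), Cp2ZrCl2 (25 mol%), CH2Cl2, 0 °C to rt; then I2, THF, −30 °C; aq. K2CO3
Reagents that add atoms: trimethylaluminium, C[Al](C)C; iodine, II
Why: Zirconium-catalysed carboalumination adds methyl and aluminium syn across the terminal alkyne with aluminium at the terminal carbon, and iodinolysis with retention gives the (E)-iodide.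

Step 10
Reactants: 18 (E)-3-iodo-2-methylprop-2-en-1-ol
Product: 19 (E)-3-iodo-2-methylprop-2-enal
Conditions: MnO2, CH2Cl2, rt
Reagents that add atoms: none
Why: Allylic alcohol oxidation with MnO2, which does not isomerise the alkene.

Step 11
Reactants: 19 (E)-3-iodo-2-methylprop-2-enal
Product: 20 (E)-1-iodo-2-methylbuta-1,3-diene
Conditions: Ph3PCH3Br, n-BuLi, Et2O, 0 °C; add 19, −78 °C to rt; kept as a solution in Et2O
Reagents that add atoms: methyltriphenylphosphonium bromide, C[P+](c1ccccc1)(c1ccccc1)c1ccccc1.[Br-]
Why: Wittig methylenation of the enal forms the terminal alkene and leaves the geometry of the trisubstituted iodoalkene unchanged.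

Step 12
Reactants: 15 enol-lactone iodide; 20 (E)-1-iodo-2-methylbuta-1,3-diene
Product: 22 enol-lactone triene (9-[(2E)-3-methylpenta-2,4-dien-1-yl]), via alkylzinc iodide 21 (not isolated)
Conditions: Zn dust (activated with TMSCl and 1,2-dibromoethane), LiCl, THF, 40 °C; then 20, PdCl2(dppf) (5 mol%), THF, rt
Reagents that add atoms: none
Why: Negishi coupling: zinc insertion into the primary iodide and palladium-catalysed sp3–sp2 coupling with the alkenyl iodide should proceed with retention of the (E) geometry, and alkylzinc reagents tolerate the enol lactone.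

Step 13
Reactants: 22 enol-lactone triene
Product: 24 2-(trimethylsilyl)ethyl ester of the 6-oxo acid (trans-decalin), via lithium enolate 23 (not isolated)
Conditions: Me3SiCH2CH2OH, n-BuLi, THF, −78 °C; add 22, −78 to −30 °C; then AcOH, −78 °C
Reagents that add atoms: 2-(trimethylsilyl)ethanol, OCC[Si](C)(C)C
Why: Acyl transfer from the enol lactone (an activated ester) to the alkoxide releases the C5=C6 enolate regiospecifically, and kinetic protonation at C5 from the face opposite the axial 4- and 10-methyl groups should give the trans ring fusion without exposing the β,γ-unsaturated ketone to base.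

Step 14
Reactants: 24 2-(trimethylsilyl)ethyl ester of the 6-oxo acid
Product: 25 6-hydroxy ester (OH equatorial, trans to 10-Me)
Conditions: SmI2 (3 equiv), H2O, THF, 0 °C to rt
Reagents that add atoms: none
Why: Single-electron-transfer reduction of the ketone (ketyl radical anion, second electron, protonation) should, like a dissolving-metal reduction, give the thermodynamically preferred equatorial alcohol, the axial epimer being destabilised by 1,3-diaxial contacts with the 4- and 10-methyl groups; without an amine additive the diene and the ester should survive.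

Step 15
Reactants: 25 6-hydroxy ester
Product: 26 6-acetoxy ester
Conditions: Ac2O, pyridine, DMAP (cat.), CH2Cl2, rt
Reagents that add atoms: acetic anhydride, CC(=O)OC(C)=O
Why: DMAP-catalysed acylation of the secondary alcohol with retention at C6.

Step 16
Reactants: 26 6-acetoxy ester
Product: 27 target acid
Conditions: Bu4NF, THF, 0 °C to rt; aq. NH4Cl
Reagents that add atoms: none
Why: Fluoride attacks silicon and the 2-(trimethylsilyl)ethyl ester fragments with loss of ethene, which frees the hindered acid without acyl substitution and so should spare the acetate.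

Compound list
1 | methyl 2-methyl-3-oxopentanoate (racemic) | CCC(=O)C(C)C(=O)OC | starting material
2 | acrolein (prop-2-enal) | C=CC=O | starting material
3 | methyl (S)-2-methyl-3-oxo-2-(3-oxopropyl)pentanoate (not isolated) | O=CCC[C@](C(=O)CC)(C)C(=O)OC | intermediate
4 | methyl (S)-1,3-dimethyl-2-oxocyclohex-3-ene-1-carboxylate | O=C1C(C)=CCC[C@]1(C)C(=O)OC | intermediate
5 | lithium (S)-6-(methoxycarbonyl)-2,6-dimethylcyclohex-1-en-1-olate (not isolated) | [Li+].[O-]C1=C(C)CCC[C@]1(C)C(=O)OC | intermediate
6 | methyl (S)-1,3-dimethyl-2-(trifluoromethylsulfonyloxy)cyclohex-2-ene-1-carboxylate | O=S(=O)(OC1=C(C)CCC[C@]1(C)C(=O)OC)C(F)(F)F | intermediate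
7 | ethynyltrimethylsilane | C#C[Si](C)(C)C | starting material
8 | methyl (S)-1,3-dimethyl-2-[(trimethylsilyl)ethynyl]cyclohex-2-ene-1-carboxylate | C[Si](C)(C)C#CC1=C(C)CCC[C@]1(C)C(=O)OC | intermediate
9 | (S)-2-ethynyl-1,3-dimethylcyclohex-2-ene-1-carboxylic acid | C#CC1=C(C)CCC[C@]1(C)C(=O)O | intermediate
10 | (S)-4,7a-dimethyl-3-methylidene-5,6,7,7a-tetrahydro-2-benzofuran-1(3H)-one (dienyl enol lactone; diene C7=C6–C5=C10; C6–O–C(=O)–C4 lactone) | C=C1C2=C(C)CCC[C@]2(C)C(=O)O1 | intermediate
11 | buta-2,3-dienoic acid | C=C=CC(=O)O | starting material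
12 | tricyclic enol-lactone acid: 4,10-dimethyl-8-methylidene octalin with C5=C6, the C6 enol oxygen acylated by the C4 carboxyl (five-membered enol lactone), 9-CO2H; 4-Me, 10-Me and 9-CO2H cis | OC(=O)[C@@H]1C(=C)CC3=C2[C@@]1(C)CCC[C@]2(C)C(=O)O3 | intermediate
13 | isobutyl carbonic mixed anhydride of 12 (not isolated) | CC(C)COC(=O)OC(=O)[C@@H]1C(=C)CC3=C2[C@@]1(C)CCC[C@]2(C)C(=O)O3 | intermediate
14 | enol-lactone alcohol: as 12 with 9-CH2OH | OC[C@@H]1C(=C)CC3=C2[C@@]1(C)CCC[C@]2(C)C(=O)O3 | intermediate
15 | enol-lactone iodide: as 12 with 9-CH2I | IC[C@@H]1C(=C)CC3=C2[C@@]1(C)CCC[C@]2(C)C(=O)O3 | intermediate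
16 | prop-2-yn-1-ol | C#CCO | starting material
17 | (E)-[3-(dimethylalumanyloxy)-2-methylprop-1-en-1-yl]dimethylalane (not isolated) | C[Al](C)OC/C(C)=C/[Al](C)C | intermediate
18 | (E)-3-iodo-2-methylprop-2-en-1-ol | OC/C(C)=C/I | intermediate
19 | (E)-3-iodo-2-methylprop-2-enal | O=C/C(C)=C/I | intermediate
20 | (E)-1-iodo-2-methylbuta-1,3-diene | C=C/C(C)=C/I | intermediate
21 | alkylzinc iodide from 15 (9-CH2ZnI; not isolated) | I[Zn]C[C@@H]1C(=C)CC3=C2[C@@]1(C)CCC[C@]2(C)C(=O)O3 | intermediate
22 | enol-lactone triene: as 12 with 9-[(2E)-3-methylpenta-2,4-dien-1-yl] | C=C/C(C)=C/C[C@@H]1C(=C)CC3=C2[C@@]1(C)CCC[C@]2(C)C(=O)O3 | intermediate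
23 | lithium C5=C6 enolate of 24 (not isolated) | [Li+].C=C/C(C)=C/C[C@@H]1C(=C)CC([O-])=C2[C@@]1(C)CCC[C@]2(C)C(=O)OCC[Si](C)(C)C | intermediate
24 | 2-(trimethylsilyl)ethyl 4,10-dimethyl-8-methylidene-9-[(2E)-3-methylpenta-2,4-dien-1-yl]-6-oxodecalin-4-carboxylate; trans-decalin, 5-H trans to 10-Me; 4-Me, 10-Me and C9 chain cis | C=C/C(C)=C/C[C@@H]1C(=C)CC(=O)[C@H]2[C@@]1(C)CCC[C@]2(C)C(=O)OCC[Si](C)(C)C | intermediate
25 | 6-hydroxy analogue of 24; OH equatorial, cis to 5-H, trans to 10-Me | C=C/C(C)=C/C[C@@H]1C(=C)C[C@@H](O)[C@H]2[C@@]1(C)CCC[C@]2(C)C(=O)OCC[Si](C)(C)C | intermediate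
26 | 6-acetoxy analogue of 25 | C=C/C(C)=C/C[C@@H]1C(=C)C[C@@H](OC(C)=O)[C@H]2[C@@]1(C)CCC[C@]2(C)C(=O)OCC[Si](C)(C)C | intermediate
27 | (4S,5S,6R,9R,10S)-6-acetoxy-4,10-dimethyl-8-methylidene-9-[(2E)-3-methylpenta-2,4-dien-1-yl]decalin-4-carboxylic acid (CNP0240327.3) | C=C/C(C)=C/C[C@@H]1C(=C)C[C@@H](OC(C)=O)[C@H]2[C@@]1(C)CCC[C@]2(C)C(=O)O | target

Total step count: 16 (13 on the main line, 3 for iodide 20).
Longest linear sequence: 13 steps (steps 1–8 and 12–16).

Steps most likely to fail

1. Step 6. The dienophile may add with its carboxyl endo, which gives the C9 epimer. Bond formation at the fully substituted C10 terminus may also be outrun by oligomerisation of the allene or by a 1,5-hydrogen shift in the diene. Fallback, from 10 back to 12: the cycloaddition of 10 with 11 is run as in step 6 and allowed to give the C9-epimeric adduct acid F1. Treatment of F1 with LiN(i-Pr)2 (2.2 equiv) in THF at −78 to −40 °C gives the dilithium dienediolate F2, in which C9 is planar. Protonation with acetic acid at −78 °C should occur at the α-carbon from the face opposite the pseudo-axial 10-methyl and return the route at 12. Control of C9 is thus moved from the exo/endo topology of the cycloaddition to a substrate-controlled kinetic protonation.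

2. Step 14. Protonation of the C6 carbanion may show poor facial selectivity and give the axial alcohol. The C8=C17 alkene may migrate into conjugation before reduction, or the diene may be partly reduced. Fallback, from 24 back to 26: NaBH4 in MeOH/THF at −20 °C delivers hydride from the open face, anti to the two axial methyl groups, and gives the axial C6 alcohol F3. Mitsunobu reaction of F3 with acetic acid (PPh3, diisopropyl azodicarboxylate, toluene, 0 °C to rt) inverts C6 and installs the acetate in the same operation, rejoining the route at 26. Thermodynamic electron-transfer reduction is thus replaced by kinetic reduction plus SN2 inversion.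

3. Step 12. Zinc insertion into the β-branched iodide may be sluggish, the alkylpalladium species may undergo β-hydride elimination, or the volatile dienyl iodide may be lost. Fallback, from 15 back to 22: commercial 3-methyl-2,5-dihydrothiophene 1,1-dioxide F4 is deprotonated with LiN(SiMe3)2 in THF/DMPU at −78 °C in the presence of 15. Alkylation at C2 of the sulfolene should give the 2-alkyl-3-methyl-3-sulfolene F5, whose extra stereocentre is of no consequence. Heating F5 in toluene with pyridine at 110 °C extrudes SO2 in a cheletropic, disrotatory manner and should give the (E)-diene 22. The side chain is thus made by alkylation and extrusion instead of cross-coupling, and steps 9–11 are not needed.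

Further compounds
F1 | step 6 | C9-epimeric adduct acid (9-epi-12; 9-CO2H trans to 10-Me) | OC(=O)[C@H]1C(=C)CC3=C2[C@@]1(C)CCC[C@]2(C)C(=O)O3
F2 | step 6 | dilithium dienediolate of F1 (C9 planar) | [Li+].[Li+].[O-]C([O-])=C1C(=C)CC3=C2[C@@]1(C)CCC[C@]2(C)C(=O)O3
F3 | step 14 | axial C6 alcohol (6-epi-25) | C=C/C(C)=C/C[C@@H]1C(=C)C[C@H](O)[C@H]2[C@@]1(C)CCC[C@]2(C)C(=O)OCC[Si](C)(C)C
F4 | step 12 | 3-methyl-2,5-dihydrothiophene 1,1-dioxide | CC1=CCS(=O)(=O)C1
F5 | step 12 | 2-alkylated 3-methyl-3-sulfolene (sulfolene C2 attached to C11 of the enol-lactone core) | O=S1(=O)CC=C(C)C1C[C@@H]2C(=C)CC4=C3[C@@]2(C)CCC[C@]3(C)C(=O)O4
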